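**Plan**

- Retrosynthesis: the oxirane CH2–O bond and the aryl tiglate ester are cut first. The quaternary C–O bond and the C–Br bond of a bromomethyl cyclic carbonate are then cut together, which reveals a 2-arylallyl isobutyrate whose phenol is a tert-butyl carbonate.
- That alkene is cut at the isobutyrate ester, the allylic C–O bond, the carbonate and the aryl–alkenyl C–C bond, back to 4-methoxy-3-methylphenol and an isopropenyl boronate.
- Enabling feature: the phenolic oxygen on C1 of the benzene ring is ortho to C2, which carries the quaternary oxirane carbon. A carbonyl on that oxygen therefore closes a six-membered ring (carbonyl O, carbonate C, phenolic O, C1, C2, quaternary C) and hands over the oxygen that ends in the oxirane.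
- Forward: arene bromination and Suzuki coupling join the three-carbon chain. The six-membered cyclic carbonate is the first new ring (step 6) and is opened again in step 7. The oxirane closes last (step 8).
- The only stereocentre is set in step 6 by the chiral catalyst–bromine complex, and no bond to it is broken afterwards.

Key step: step 6

Assumption: the facial sense of the cinchona catalyst on this new substrate class cannot be predicted with confidence; the route is written for the (S)-bromide, and one calibration run would settle the choice between the pseudoenantiomeric (DHQD)2PHAL and (DHQ)2PHAL.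

**Route**

Step 1
Reactants: 1 4-methoxy-3-methylphenol
Product: 2 2-bromo-4-methoxy-5-methylphenol
Conditions: NBS (1.0 equiv), MeCN, 0 °C
Reagents that add atoms: N-bromosuccinimide, O=C1CCC(=O)N1Br
Why: Electrophilic aromatic bromination directed by the free hydroxyl, whose para position is blocked by OMe, should go to the ortho carbon that is also para to the methyl group and not flanked by it.

Step 2
Reactants: 2 2-bromo-4-methoxy-5-methylphenol; 3 isopropenylboronic acid pinacol ester
Product: 4 4-methoxy-5-methyl-2-(prop-1-en-2-yl)phenol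
Conditions: Pd(PPh3)4 (5 mol %), K2CO3, 1,4-dioxane/H2O, 90 °C
Reagents that add atoms: isopropenylboronic acid pinacol ester (3), CC(=C)B1OC(C)(C)C(C)(C)O1
Why: Suzuki–Miyaura coupling of an aryl bromide with an alkenyl boronate under zerovalent palladium tolerates the free phenol and forms the aryl–alkenyl bond.

Step 3
Reactants: 4 4-methoxy-5-methyl-2-(prop-1-en-2-yl)phenol; 5 di-tert-butyl dicarbonate
Product: 6 tert-butyl [4-methoxy-5-methyl-2-(prop-1-en-2-yl)phenyl] carbonate
Conditions: Boc2O, DMAP (10 mol %), MeCN, rt
Reagents that add atoms: di-tert-butyl dicarbonate (5), CC(C)(C)OC(=O)OC(=O)OC(C)(C)C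
Why: DMAP-catalysed O-tert-butoxycarbonylation of a phenol is a standard acyl transfer and installs the carbonate that later serves as the oxygen donor.

Step 4
Reactants: 6 tert-butyl [4-methoxy-5-methyl-2-(prop-1-en-2-yl)phenyl] carbonate
Product: 7 tert-butyl [2-(3-hydroxyprop-1-en-2-yl)-4-methoxy-5-methylphenyl] carbonate
Conditions: SeO2 (0.3 equiv), t-BuOOH (2 equiv), CH2Cl2, rt
Reagents that add atoms: tert-butyl hydroperoxide, CC(C)(C)OO (terminal oxygen source, relayed by selenium dioxide, O=[Se]=O)
Why: Riley-type allylic oxidation with catalytic SeO2 and t-BuOOH (ene reaction then [2,3]-sigmatropic shift) should hydroxylate the only allylic position of the alkene, the isopropenyl methyl, while the aryl carbonate and the ring methyl stay untouched at room temperature.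

Step 5
Reactants: 7 tert-butyl [2-(3-hydroxyprop-1-en-2-yl)-4-methoxy-5-methylphenyl] carbonate; 8 isobutyryl chloride
Product: 9 2-[2-(tert-butoxycarbonyloxy)-5-methoxy-4-methylphenyl]prop-2-en-1-yl 2-methylpropanoate
Conditions: i-PrCOCl, pyridine, DMAP (cat.), CH2Cl2, 0 °C
Reagents that add atoms: isobutyryl chloride (8), CC(C)C(Cl)=O
Why: Acylation of the primary allylic alcohol with an acid chloride under nucleophilic catalysis is fast at 0 °C and should outrun any transfer of the Boc group from the phenol oxygen.

Step 6
Reactants: 9 2-[2-(tert-butoxycarbonyloxy)-5-methoxy-4-methylphenyl]prop-2-en-1-yl 2-methylpropanoate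
Product: 11 [(4S)-4-(bromomethyl)-6-methoxy-7-methyl-2-oxo-4H-1,3-benzodioxin-4-yl]methyl 2-methylpropanoate, via tert-butoxy-benzodioxinylium ion 10 (not isolated)
Conditions: NBS (1.1 equiv), hydroquinidine or hydroquinine 1,4-phthalazinediyl diether, (DHQD)2PHAL or (DHQ)2PHAL (10 mol %, the pseudoenantiomer chosen to give (S)-11), CHCl3/n-hexane 1:1, 4 Å MS, −40 °C, dark
Reagents that add atoms: N-bromosuccinimide, O=C1CCC(=O)N1Br
Why: Proposed new method: the catalyst–NBS complex transfers Br+ to the CH2 terminus of the 1,1-disubstituted styrene, the developing benzylic cation is captured by the carbonyl oxygen of the ortho tert-butyl carbonate to give dioxinylium ion 10, and loss of the tert-butyl group as 2-methylpropene (its proton ending on succinimide) makes the new C–O bond irreversible. The closest known reaction types are the cinchona-alkaloid-catalysed enantioselective halolactonization of 1,1-disubstituted styrenes and the halocyclization of homoallylic tert-butyl carbonates to cyclic carbonates; an aryl tert-butyl carbonate has not been shown as the nucleophile. The cyclic carbonate ring closes in the 6-exo-trig mode, attack at the benzylic (Markovnikov) carbon being preferred over 7-endo attack at CH2. The quaternary stereocentre is set by the chiral catalyst–bromine complex, which exposes one face of the prochiral alkene carbon to the internal oxygen nucleophile. The step needs alkene-over-arene chemoselectivity, secured by the O-acylated (deactivated) phenol and the far higher reactivity of the styrene, and carbonate-over-ester participation, secured because the isobutyrate can only form a reversible dioxolanylium ion that has no group to shed.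

Step 7
Reactants: 11 [(4S)-4-(bromomethyl)-6-methoxy-7-methyl-2-oxo-4H-1,3-benzodioxin-4-yl]methyl 2-methylpropanoate; 12 2-(trimethylsilyl)ethanol; 13 tigloyl chloride
Product: 15 2-[(2S)-1-bromo-3-(2-methylpropanoyloxy)-2-{[2-(trimethylsilyl)ethoxy]carbonyloxy}propan-2-yl]-4-methoxy-5-methylphenyl (E)-2-methylbut-2-enoate, via sodium phenoxide 14 (not isolated)
Conditions: 12 (1.1 equiv), NaH (1.05 equiv), THF, 0 °C; add to 11, THF, −78 °C; then 13 (1.3 equiv), −78 to 0 °C
Reagents that add atoms: 2-(trimethylsilyl)ethanol (12), C[Si](C)(C)CCO; tigloyl chloride (13), C/C=C(\C)C(Cl)=O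
Why: Alkoxide transcarbonation of the activated cyclic aryl alkyl carbonate expels the phenoxide as the better leaving group and leaves the tertiary oxygen as its 2-(trimethylsilyl)ethyl carbonate, and phenoxide 14 is O-acylated in the same flask by the acid chloride before it can displace the neopentyl-type bromide, with no bond to the stereocentre touched.

Step 8
Reactants: 15 2-[(2S)-1-bromo-3-(2-methylpropanoyloxy)-2-{[2-(trimethylsilyl)ethoxy]carbonyloxy}propan-2-yl]-4-methoxy-5-methylphenyl (E)-2-methylbut-2-enoate
Product: 18 [(2R)-2-{5-methoxy-4-methyl-2-[(E)-2-methylbut-2-enoyloxy]phenyl}oxiran-2-yl]methyl 2-methylpropanoate, via carbonate monoanion 16 (not isolated), via tertiary alkoxide 17 (not isolated)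
Conditions: Bu4NF (TBAF, 1.1 equiv), THF, 0 °C, N2 sweep
Reagents that add atoms: none
Why: Fluoride attack on silicon triggers the usual β-elimination of a 2-(trimethylsilyl)ethyl carbonate to ethene and carbonate monoanion 16, which loses CO2 to alkoxide 17, and this closes the oxirane by 3-exo-tet intramolecular Williamson displacement of the primary bromide with the C–O bond at the stereocentre retained, so that (S)-15 should give (R)-18 by a change of CIP priorities only.

**Compound list**

1 | 4-methoxy-3-methylphenol | Cc1cc(O)ccc1OC | starting material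
2 | 2-bromo-4-methoxy-5-methylphenol | Cc1cc(O)c(Br)cc1OC | intermediate
3 | isopropenylboronic acid pinacol ester | CC(=C)B1OC(C)(C)C(C)(C)O1 | starting material
4 | 4-methoxy-5-methyl-2-(prop-1-en-2-yl)phenol | Cc1cc(O)c(C(C)=C)cc1OC | intermediate
5 | di-tert-butyl dicarbonate | CC(C)(C)OC(=O)OC(=O)OC(C)(C)C | starting material
6 | tert-butyl [4-methoxy-5-methyl-2-(prop-1-en-2-yl)phenyl] carbonate | CC(C)(C)OC(=O)Oc1cc(C)c(OC)cc1C(C)=C | intermediate
7 | tert-butyl [2-(3-hydroxyprop-1-en-2-yl)-4-methoxy-5-methylphenyl] carbonate | CC(C)(C)OC(=O)Oc1cc(C)c(OC)cc1C(=C)CO | intermediate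
8 | isobutyryl chloride | CC(C)C(Cl)=O | starting material
9 | 2-[2-(tert-butoxycarbonyloxy)-5-methoxy-4-methylphenyl]prop-2-en-1-yl 2-methylpropanoate | CC(C)(C)OC(=O)Oc1cc(C)c(OC)cc1C(=C)COC(=O)C(C)C | intermediate
10 | (4S)-4-(bromomethyl)-2-tert-butoxy-6-methoxy-7-methyl-4-[(2-methylpropanoyloxy)methyl]-4H-1,3-benzodioxin-2-ylium succinimidate | CC(C)(C)OC1=[O+][C@@](COC(=O)C(C)C)(CBr)c2cc(OC)c(C)cc2O1.O=C1CCC(=O)[N-]1 | intermediate (not isolated)
11 | [(4S)-4-(bromomethyl)-6-methoxy-7-methyl-2-oxo-4H-1,3-benzodioxin-4-yl]methyl 2-methylpropanoate | O=C1Oc2cc(C)c(OC)cc2[C@](COC(=O)C(C)C)(CBr)O1 | intermediate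
12 | 2-(trimethylsilyl)ethanol | C[Si](C)(C)CCO | starting material
13 | tigloyl chloride, (E)-2-methylbut-2-enoyl chloride | C/C=C(\C)C(Cl)=O | starting material
14 | sodium 2-[(2S)-1-bromo-3-(2-methylpropanoyloxy)-2-{[2-(trimethylsilyl)ethoxy]carbonyloxy}propan-2-yl]-4-methoxy-5-methylphenolate | [Na+].[O-]c1cc(C)c(OC)cc1[C@](COC(=O)C(C)C)(CBr)OC(=O)OCC[Si](C)(C)C | intermediate (not isolated)
15 | 2-[(2S)-1-bromo-3-(2-methylpropanoyloxy)-2-{[2-(trimethylsilyl)ethoxy]carbonyloxy}propan-2-yl]-4-methoxy-5-methylphenyl (E)-2-methylbut-2-enoate | C/C=C(\C)C(=O)Oc1cc(C)c(OC)cc1[C@](COC(=O)C(C)C)(CBr)OC(=O)OCC[Si](C)(C)C | intermediate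
16 | tetrabutylammonium (2S)-1-bromo-2-{5-methoxy-4-methyl-2-[(E)-2-methylbut-2-enoyloxy]phenyl}-3-(2-methylpropanoyloxy)propan-2-yl carbonate | CCCC[N+](CCCC)(CCCC)CCCC.C/C=C(\C)C(=O)Oc1cc(C)c(OC)cc1[C@](COC(=O)C(C)C)(CBr)OC(=O)[O-] | intermediate (not isolated)
17 | tetrabutylammonium (2S)-1-bromo-2-{5-methoxy-4-methyl-2-[(E)-2-methylbut-2-enoyloxy]phenyl}-3-(2-methylpropanoyloxy)propan-2-olate | CCCC[N+](CCCC)(CCCC)CCCC.C/C=C(\C)C(=O)Oc1cc(C)c(OC)cc1[C@](COC(=O)C(C)C)(CBr)[O-] | intermediate (not isolated)
18 | [(2R)-2-{5-methoxy-4-methyl-2-[(E)-2-methylbut-2-enoyloxy]phenyl}oxiran-2-yl]methyl 2-methylpropanoate | C/C=C(\C)C(=O)Oc1cc(C)c(OC)cc1[C@]1(COC(=O)C(C)C)CO1 | target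

**Count**

Total steps: 8. Longest linear sequence: 8 steps, from 1 to 18.

**Steps most likely to fail**

Step 6 (proposed new method). The aryl carbonate carbonyl may be too weak a nucleophile, so that the bromonium ion is diverted to dibromide, bromohydrin or ester-participation products. The catalyst may also discriminate the two alkene faces poorly. The fallback uses known chemistry, a Sharpless asymmetric epoxidation, and sets out from phenol 4. O-Acylation with tigloyl chloride 13 (Et3N, DMAP, CH2Cl2, 0 °C) would give 4-methoxy-5-methyl-2-(prop-1-en-2-yl)phenyl (E)-2-methylbut-2-enoate F1. Allylic oxidation as in step 4 (SeO2, t-BuOOH, CH2Cl2) would give 2-(3-hydroxyprop-1-en-2-yl)-4-methoxy-5-methylphenyl (E)-2-methylbut-2-enoate F2. Epoxidation of this 2-substituted allylic alcohol with Ti(OiPr)4, L-(+)-diethyl tartrate and t-BuOOH (4 Å MS, CH2Cl2, −20 °C) would give 2-[(2S)-2-(hydroxymethyl)oxiran-2-yl]-4-methoxy-5-methylphenyl (E)-2-methylbut-2-enoate F3, the tartrate fixing the face by the usual rule for allylic alcohols. Isobutyrylation with 8 (pyridine, CH2Cl2, 0 °C) then comes back to the route at target 18; the descriptor changes from S to R on acylation through CIP priorities only.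

Step 8. The liberated alkoxide may attack the neighbouring aryl tiglate carbonyl through a six-membered transition state, an O-to-O acyl shift that would be followed by phenoxide ring closure onto the bromide. The carbonate monoanion may be alkylated by the bromide to a five-membered cyclic carbonate before CO2 is lost. Basic fluoride may cleave the aryl ester. The fallback sets out from 15 and separates unmasking from ring closure. Buffered fluoride (Bu4NF/AcOH 1:1, THF, rt) would release the tertiary oxygen as the neutral alcohol, 2-[(2S)-1-bromo-2-hydroxy-3-(2-methylpropanoyloxy)propan-2-yl]-4-methoxy-5-methylphenyl (E)-2-methylbut-2-enoate F4. Silver-assisted halide abstraction (Ag2O, CH2Cl2, rt, dark) would then close the oxirane without a free alkoxide and come back to the route at 18.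

Step 4. The allylic alcohol may be over-oxidized to the 2-arylpropenal, the reaction may stall at partial conversion, and the Boc group may shift from the phenol oxygen to the new primary hydroxyl. The fallback sets out from 6 and replaces C–H oxidation by bromination and substitution. Ionic allylic bromination (NBS, CHCl3, reflux; bromine adds to the alkene terminus and an allylic proton is lost) would give tert-butyl [2-(3-bromoprop-1-en-2-yl)-4-methoxy-5-methylphenyl] carbonate F5. Displacement of the allylic bromide by cesium isobutyrate (isobutyric acid, Cs2CO3, DMF, rt) then comes back to the route at 9, passing over 7.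

**Further compounds**

F1 | step 6 | 4-methoxy-5-methyl-2-(prop-1-en-2-yl)phenyl (E)-2-methylbut-2-enoate | C/C=C(\C)C(=O)Oc1cc(C)c(OC)cc1C(C)=C
F2 | step 6 | 2-(3-hydroxyprop-1-en-2-yl)-4-methoxy-5-methylphenyl (E)-2-methylbut-2-enoate | C/C=C(\C)C(=O)Oc1cc(C)c(OC)cc1C(=C)CO
F3 | step 6 | 2-[(2S)-2-(hydroxymethyl)oxiran-2-yl]-4-methoxy-5-methylphenyl (E)-2-methylbut-2-enoate | C/C=C(\C)C(=O)Oc1cc(C)c(OC)cc1[C@]1(CO)CO1
F4 | step 8 | 2-[(2S)-1-bromo-2-hydroxy-3-(2-methylpropanoyloxy)propan-2-yl]-4-methoxy-5-methylphenyl (E)-2-methylbut-2-enoate | C/C=C(\C)C(=O)Oc1cc(C)c(OC)cc1[C@](COC(=O)C(C)C)(CBr)O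
F5 | step 4 | tert-butyl [2-(3-bromoprop-1-en-2-yl)-4-methoxy-5-methylphenyl] carbonate | CC(C)(C)OC(=O)Oc1cc(C)c(OC)cc1C(=C)CBr
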